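**Plan**
- Retrosynthesis: the pyrimidine C5–H is traced back to a C5 ester (protodecarboxylation) and the aromatic pyrimidine to its 1,4-dihydro form. That ring is then cut at C4–C5, N3–C4 and N1–C6.
- Enabling feature: pyrimidine C4 is the ring atom bonded to indole C3, so it maps onto the formyl carbon of an indole-3-carbaldehyde. N1–C2(NH2)–N3 is guanidine, and C5–C6 is a formylacetate whose ester activates C5.
- Forward: the indole ring is bought as methyl indole-3-carboxylate, dibrominated at C5/C6, stripped of the ester, formylated at C3 and N-tosylated (steps 1–4).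
- The pyrimidine ring is built last in one three-component condensation (step 5), then aromatised (step 6). The ester and the tosyl group are hydrolysed (step 7) and the carboxyl is removed (step 8).
- Stereochemistry: the target has no stereocentre. C4 of the dihydropyrimidine forms as a racemate and is flattened in step 6.

Key step: step 5

Remark: free guanidine 10 is released in the flask from its hydrochloride 9, and dihydropyrimidine 13 is racemic (its SMILES shows one enantiomer).

**Step 1**
Reactants: 1 methyl 1H-indole-3-carboxylate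
Product: 2 methyl 5,6-dibromo-1H-indole-3-carboxylate
Conditions: Br2 (2.2 equiv), AcOH, rt
Reagents that add atoms: bromine, BrBr
Why: Electrophilic aromatic bromination, in which the C3 ester blocks C3 and deactivates C2 so that both bromines enter the benzo ring at C5 (para to N1 through C7a) and C6 (para to C3a), the 5,6-pattern known for this 3-carboxylate.

**Step 2**
Reactants: 2 methyl 5,6-dibromo-1H-indole-3-carboxylate
Product: 4 5,6-dibromo-1H-indole, via 5,6-dibromo-1H-indole-3-carboxylic acid 3 (not isolated)
Conditions: NaOH, MeOH/H2O, 80 °C; then aq HCl to pH 2–3, 100 °C (sealed vessel)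
Reagents that add atoms: none
Why: Ester saponification followed by acid-promoted protodecarboxylation, which is easy for indole-3-carboxylic acids because protonation at the nucleophilic C3 gives an indoleninium ion that expels CO2.

**Step 3**
Reactants: 4 5,6-dibromo-1H-indole
Product: 6 5,6-dibromo-1H-indole-3-carbaldehyde, via iminium chloride 5 (not isolated)
Conditions: POCl3, DMF, 0 to 40 °C; then aq NaOH, 80 °C
Reagents that add atoms: N,N-dimethylformamide, CN(C)C=O; water, O
Why: Vilsmeier–Haack formylation, in which the chloroiminium ion from DMF and POCl3 attacks the most nucleophilic indole position C3 (the benzo-ring bromines do not change this preference) and the iminium salt 5 is hydrolysed by aqueous base.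

**Step 4**
Reactants: 6 5,6-dibromo-1H-indole-3-carbaldehyde
Product: 7 5,6-dibromo-1-tosyl-1H-indole-3-carbaldehyde
Conditions: NaH, THF, 0 °C; then TsCl, 0 °C to rt
Reagents that add atoms: p-toluenesulfonyl chloride, Cc1ccc(cc1)S(Cl)(=O)=O
Why: N-Sulfonylation of the sodium indolide (its N–H is acidified by the 3-formyl group) with TsCl, which withdraws the nitrogen lone pair from the aldehyde in preparation for step 5.

**Step 5**
Reactants: 7 5,6-dibromo-1-tosyl-1H-indole-3-carbaldehyde, 8 ethyl 3,3-diethoxypropanoate, 9 guanidine hydrochloride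
Product: 13 racemic ethyl 2-amino-4-(5,6-dibromo-1-tosyl-1H-indol-3-yl)-1,4-dihydropyrimidine-5-carboxylate, via guanidine 10 (not isolated), via ethyl 3-oxopropanoate 11 (not isolated), via arylidene formylacetate 12 (not isolated)
Conditions: 8 (2 equiv), 1 M aq HCl (cat.), THF, rt; then 7, 9 (2 equiv), NaHCO3 (4 equiv), DMF, 70 °C
Reagents that add atoms: none
Why: Biginelli-type three-component condensation in its bicarbonate-buffered guanidine version: dilute acid first unmasks acetal 8 to formylacetate 11, then NaHCO3 frees guanidine 10 from 9 and enolises 11, whose central carbon condenses with the formyl group of 7 (Knoevenagel, C4–C5) to give arylidene 12. Guanidine adds to the arylidene carbon of 12 (aza-Michael, N3–C4) and its second nitrogen attacks the formyl carbon, so the pyrimidine ring closes by 6-exo-trig addition to C=O followed by loss of water (N1–C6), leaving the conjugated 1,4-dihydro tautomer with the vinylogous carbamate N1–C6=C5–CO2Et. The closest known reactions are the Biginelli condensation of aryl aldehydes, β-oxo esters and guanidine hydrochloride with NaHCO3 in DMF, and Biginelli or Hantzsch condensations in which a 3,3-dialkoxypropanoate serves as the formylacetate. The new C4 stereocentre has no controlling element and forms as a racemate, which is harmless because step 6 flattens it. The step needs the aldehyde to win guanidine ahead of the ester of 11 (otherwise 2-aminopyrimidin-4-one forms) and needs C6 to come only from the acetal carbon: the N-tosyl group turns the indole aldehyde from a vinylogous formamide into a true aryl aldehyde, 8 and 9 are used in excess, and only the former acetal carbon of 11 is at the aldehyde oxidation level.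

**Step 6**
Reactants: 13 racemic ethyl 2-amino-4-(5,6-dibromo-1-tosyl-1H-indol-3-yl)-1,4-dihydropyrimidine-5-carboxylate
Product: 14 ethyl 2-amino-4-(5,6-dibromo-1-tosyl-1H-indol-3-yl)pyrimidine-5-carboxylate
Conditions: DDQ (1.1 equiv), 1,4-dioxane, rt
Reagents that add atoms: none
Why: Oxidative dehydrogenation by DDQ through hydride abstraction from the doubly activated C4–H and loss of the N1 proton, a transformation well known for 2-amino-1,4-dihydropyrimidines and driven by formation of the aromatic pyrimidine, which also removes the only stereocentre.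

**Step 7**
Reactants: 14 ethyl 2-amino-4-(5,6-dibromo-1-tosyl-1H-indol-3-yl)pyrimidine-5-carboxylate
Product: 15 2-amino-4-(5,6-dibromo-1H-indol-3-yl)pyrimidine-5-carboxylic acid
Conditions: NaOH, H2O/1,4-dioxane, 90 °C; then aq HCl to pH 4–5
Reagents that add atoms: sodium hydroxide, [Na+].[OH-]
Why: Saponification of what is now an ordinary heteroaryl ester together with nucleophilic N-desulfonylation, hydroxide attacking sulfur and expelling an indolide stabilised by the electron-poor pyrimidinyl group at C3, as is usual for N-tosyl 3-(pyrimidin-4-yl)indoles.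

**Step 8**
Reactants: 15 2-amino-4-(5,6-dibromo-1H-indol-3-yl)pyrimidine-5-carboxylic acid
Product: 16 meridianin F, 4-(5,6-dibromo-1H-indol-3-yl)pyrimidin-2-amine
Conditions: Ag2CO3 (10 mol %), AcOH (cat.), DMSO, 120 °C
Reagents that add atoms: none
Why: Silver-catalysed protodecarboxylation of a heteroaromatic carboxylic acid, in which the silver carboxylate loses CO2 to a C5–silver species (favoured by the electron-poor ring and the ortho indolyl group that twists the carboxylate out of plane) that AcOH protonates, the C–Br bonds being inert to Ag2CO3.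

**Compound list**
1 | methyl 1H-indole-3-carboxylate | COC(=O)c1c[nH]c2ccccc12 | starting material
2 | methyl 5,6-dibromo-1H-indole-3-carboxylate | COC(=O)c1c[nH]c2cc(Br)c(Br)cc12 | intermediate
3 | 5,6-dibromo-1H-indole-3-carboxylic acid (not isolated) | OC(=O)c1c[nH]c2cc(Br)c(Br)cc12 | intermediate
4 | 5,6-dibromo-1H-indole | Brc1cc2cc[nH]c2cc1Br | intermediate
5 | N-[(5,6-dibromo-1H-indol-3-yl)methylene]-N-methylmethanaminium chloride (not isolated) | C[N+](C)=Cc1c[nH]c2cc(Br)c(Br)cc12.[Cl-] | intermediate
6 | 5,6-dibromo-1H-indole-3-carbaldehyde | O=Cc1c[nH]c2cc(Br)c(Br)cc12 | intermediate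
7 | 5,6-dibromo-1-tosyl-1H-indole-3-carbaldehyde | O=Cc1cn(S(=O)(=O)c2ccc(C)cc2)c2cc(Br)c(Br)cc12 | intermediate
8 | ethyl 3,3-diethoxypropanoate | CCOC(=O)CC(OCC)OCC | starting material
9 | guanidine hydrochloride | Cl.NC(N)=N | starting material
10 | guanidine, free base (not isolated) | NC(N)=N | intermediate
11 | ethyl 3-oxopropanoate, the formylacetate (not isolated) | CCOC(=O)CC=O | intermediate
12 | ethyl 2-formyl-3-(5,6-dibromo-1-tosyl-1H-indol-3-yl)acrylate, alkene geometry not defined (not isolated) | CCOC(=O)C(C=O)=Cc1cn(S(=O)(=O)c2ccc(C)cc2)c2cc(Br)c(Br)cc12 | intermediate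
13 | ethyl 2-amino-4-(5,6-dibromo-1-tosyl-1H-indol-3-yl)-1,4-dihydropyrimidine-5-carboxylate, racemic, one enantiomer drawn | CCOC(=O)C1=CNC(N)=N[C@@H]1c1cn(S(=O)(=O)c2ccc(C)cc2)c2cc(Br)c(Br)cc12 | intermediate
14 | ethyl 2-amino-4-(5,6-dibromo-1-tosyl-1H-indol-3-yl)pyrimidine-5-carboxylate | CCOC(=O)c1cnc(N)nc1-c1cn(S(=O)(=O)c2ccc(C)cc2)c2cc(Br)c(Br)cc12 | intermediate
15 | 2-amino-4-(5,6-dibromo-1H-indol-3-yl)pyrimidine-5-carboxylic acid | Nc1ncc(C(=O)O)c(-c2c[nH]c3cc(Br)c(Br)cc23)n1 | intermediate
16 | meridianin F, 4-(5,6-dibromo-1H-indol-3-yl)pyrimidin-2-amine | Nc1nccc(-c2c[nH]c3cc(Br)c(Br)cc23)n1 | target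

**Step count**
Total steps: 8. Longest linear sequence: 8 steps (1 to 16); 8 and 9 enter at step 5.

**Steps most likely to fail**

Step 5. Guanidine and the unmasked formylacetate may be consumed in their own two-component cyclisation to 2-aminopyrimidin-4-one. The formylacetate may also self-condense, and guanidine may strip the tosyl group early, which would turn the aldehyde back into an unreactive vinylogous formamide. Fallback, setting out from 7 (with 8) and returning at 13: the same three ring bonds are made with thiourea under acid (Me3SiCl, MeCN/DMF, rt), where the acetal ionises on its own and no free guanidine is present. This should give ethyl 4-(5,6-dibromo-1-tosyl-1H-indol-3-yl)-2-thioxo-1,2,3,4-tetrahydropyrimidine-5-carboxylate F1. S-Methylation (MeI, K2CO3, acetone) would give the cyclic isothiourea ethyl 4-(5,6-dibromo-1-tosyl-1H-indol-3-yl)-2-(methylthio)-1,4-dihydropyrimidine-5-carboxylate F2. Ammonia with NH4OAc (sealed tube, heat) then displaces methanethiol and delivers 13.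

Step 8. The C5 carboxylate lies β to both ring nitrogens and has no α-heteroatom, so exchange of CO2 for silver may stall, and forcing the temperature may erode the C–Br bonds. Fallback, setting out from 13 and returning at 16: the carboxyl is removed before aromatisation, while it is still part of a β-amino acrylate. Me3SiI (MeCN, 60 °C; then MeOH) cleaves the ethyl ester at the alkyl–oxygen bond, which the hydroxide-resistant vinylogous carbamate still allows, to give 2-amino-4-(5,6-dibromo-1-tosyl-1H-indol-3-yl)-1,4-dihydropyrimidine-5-carboxylic acid F3. On warming in dioxane this acid should lose CO2 through C5 protonation and give 4-(5,6-dibromo-1-tosyl-1H-indol-3-yl)-1,4-dihydropyrimidin-2-amine F4. DDQ would aromatise it to 4-(5,6-dibromo-1-tosyl-1H-indol-3-yl)pyrimidin-2-amine F5, and NaOH in aqueous dioxane removes the tosyl group to reach 16.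

Step 2. Loss of CO2 from the electron-poor dibromo acid may be incomplete, and the freed 3-unsubstituted indole may oligomerise in hot acid. Fallback, setting out from 2 and returning at 7: the C3 carbon is kept and only its oxidation level is adjusted, which also bypasses step 3. NaH/TsCl gives methyl 5,6-dibromo-1-tosyl-1H-indole-3-carboxylate F6. iBu2AlH (CH2Cl2, −78 to 0 °C) reduces it to (5,6-dibromo-1-tosyl-1H-indol-3-yl)methanol F7, and MnO2 (CH2Cl2, rt) oxidises this alcohol to 7.

**Further compounds**
F1 | step 5 | ethyl 4-(5,6-dibromo-1-tosyl-1H-indol-3-yl)-2-thioxo-1,2,3,4-tetrahydropyrimidine-5-carboxylate (racemic) | CCOC(=O)C1=CNC(=S)NC1c1cn(S(=O)(=O)c2ccc(C)cc2)c2cc(Br)c(Br)cc12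
F2 | step 5 | ethyl 4-(5,6-dibromo-1-tosyl-1H-indol-3-yl)-2-(methylthio)-1,4-dihydropyrimidine-5-carboxylate (racemic) | CCOC(=O)C1=CNC(SC)=NC1c1cn(S(=O)(=O)c2ccc(C)cc2)c2cc(Br)c(Br)cc12
F3 | step 8 | 2-amino-4-(5,6-dibromo-1-tosyl-1H-indol-3-yl)-1,4-dihydropyrimidine-5-carboxylic acid (racemic) | OC(=O)C1=CNC(N)=NC1c1cn(S(=O)(=O)c2ccc(C)cc2)c2cc(Br)c(Br)cc12
F4 | step 8 | 4-(5,6-dibromo-1-tosyl-1H-indol-3-yl)-1,4-dihydropyrimidin-2-amine (racemic) | NC1=NC(C=CN1)c1cn(S(=O)(=O)c2ccc(C)cc2)c2cc(Br)c(Br)cc12
F5 | step 8 | 4-(5,6-dibromo-1-tosyl-1H-indol-3-yl)pyrimidin-2-amine | Nc1nccc(-c2cn(S(=O)(=O)c3ccc(C)cc3)c3cc(Br)c(Br)cc23)n1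
F6 | step 2 | methyl 5,6-dibromo-1-tosyl-1H-indole-3-carboxylate | COC(=O)c1cn(S(=O)(=O)c2ccc(C)cc2)c2cc(Br)c(Br)cc12
F7 | step 2 | (5,6-dibromo-1-tosyl-1H-indol-3-yl)methanol | OCc1cn(S(=O)(=O)c2ccc(C)cc2)c2cc(Br)c(Br)cc12
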